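A factor of 2.65 in left-handed substrate consumed by 3.00 h was what 4.00 times the coupling partner bought between Tuesday's run and Wednesday's, so I told you that your hunch, consumption in step with the charge, failed on the readings and that the logarithm served better.

common to all: left-handed substrate 0.30 M; right-handed substrate 0.30 M; catalyst 1.5 mol%

|  | coupling partner | remark | time |
|---|---|---|---|
| Tuesday's | 0.60 equiv | run made earlier |  |
| Wednesday's | 2.4 equiv | run made earlier |  |
| flask | 1.20 equiv |  | 5.0 h |

| run | time / h | left-handed substrate / % | right-handed substrate / % |
|---|---|---|---|
| Tuesday's | 0.250 | 44.0 | 49.7 |
| Tuesday's | 0.417 | 42.2 | 49.0 |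
| Tuesday's | 0.833 | 38.8 | 49.0 |
| Tuesday's | 1.50 | 36.8 | 48.9 |
| Tuesday's | 3.00 | 35.8 | 48.5 |
| Wednesday's | 0.250 | 31.4 | 47.8 |
| Wednesday's | 0.417 | 24.8 | 46.4 |
| Wednesday's | 0.833 | 18.4 | 44.9 |
| Wednesday's | 1.50 | 14.4 | 43.6 |
| Wednesday's | 3.00 | 12.4 | 43.4 |

(readings scatter by 0.3 percentage points)

- catalyst is single-handed; left-handed substrate and right-handed substrate are mirror images of each other, charged as a racemate, each of them at the stated concentration
- an excess is below zero if the other one leads

- part of the left-handed substrate and right-handed substrate charged together that has reacted at 5.0 h
- excess of left-handed product over right-handed product in the product at 5.0 h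
- excess of right-handed substrate over left-handed substrate among what is left of the two at 5.0 h

With the charges of catalyst and substrate held as in these runs, the natural logarithm of the left-handed substrate's starting share over what remains adds up the product of partner and active catalyst over time. I took whatever fades in these runs to fade on a clock of its own, an assumption under which that logarithm grows in proportion to the partner's charge. I divided the logarithm at the last reading by the equivalents charged, which gave 0.557 per equivalent on Tuesday's run and 0.581 on Wednesday's. I carried their mean, 0.569, as the reach per equivalent. For the new flask at 1.20 equiv, my reach left 25.3 % of left-handed substrate. The forecast, a separate reckoning from this one, stood at 28.1 % reacted, 76.5 % product excess and 29.9 % substrate excess, on the ground that the “plateaus come from the catalyst dying”.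

The flask gave 28.8 % reacted, 75.4 % product excess and 30.6 % substrate excess, and the forecast held within its margins.

    coupling partner + catalyst + left-handed substrate → catalyst + left-handed product (k = 0.636 M⁻² s⁻¹)
    coupling partner + catalyst + right-handed substrate → catalyst + right-handed product (k = 0.0664 M⁻² s⁻¹)
    2 coupling partner → self-condensation product (k = 9.02 × 10⁻⁴ M⁻¹ s⁻¹)
    coupling partner → decomposed reagent (k = 6.45 × 10⁻⁴ s⁻¹)
    coupling partner ⇌ dormant form (K = 2.10, k = 0.0119 s⁻¹)

At 5.00 h the catalyst in this flask stood at 100 % of its charge and the coupling partner, the limiting reagent, at 0.032 % of its own. Its left-handed substrate gave a reach of 0.588 per equivalent against the carried 0.569. For the neighbour charged with 0.300 equiv, the carried reach gave 42.2 % of left-handed substrate, and that flask stood at 42.4 %.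

Readings and results stem from a simulated flask with constants of no real substance, noise included.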